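A direct plan would keep ring A ready-made: 2,3,5,6-tetramethoxyphenol A1 would be C-acylated at its last free carbon with 3-(3,4-dimethoxyphenyl)prop-2-ynoyl chloride A2 to give aryl ynone A3, and ring C would be closed by a demethylative 6-endo oxa-cyclisation of A3. The acylation would be its weakest step: the site lies between two methoxy groups, O-acylation competes, and the Lewis acid could cleave ethers or add HCl to the ynone. The demethylative cyclisation would be the next: it lacks precedent without an added electrophile and would have to beat 5-exo closure. The metalation–borylation–oxidation needed to make A1 would add length without adding skeletal complexity.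

The route builds ring A last and from open-chain carbons. The C6–C7–C8 triad (OMe, OH, OMe) is 1,3-dimethoxyacetone, whose carbonyl oxygen becomes the lone free 7-OH; C5, C4a and C8a come from an acyl ketene acetal, whose ketene-acetal carbon keeps one methoxy group as 5-OMe and whose ester carbon becomes the phenolic C8a–O1. One base-mediated [3+3] operation forms C5–C6 and C8–C8a, aromatises, and lets the new C8a phenoxide close ring C onto the enol-ether side chain. Thus no crowded arene is acylated, no aryl ether is cleaved in a cyclisation, no arene is oxygenated separately, and the 5-OMe/7-OH pattern needs no protecting group.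

Key step: step 3

Remark: methyl 3,3-dimethoxyprop-2-enoate is taken as a purchasable ketene acetal (as its ethyl/ethoxy homologue is); the geometry of the enol-ether double bonds formed on the way is of no consequence, since it is lost on ring closure.

Step 1
Reactants: 1 3-(3,4-dimethoxyphenyl)prop-2-ynoic acid; 2 methyl 3,3-dimethoxyprop-2-enoate
Product: 4 methyl 2-(dimethoxymethylidene)-5-(3,4-dimethoxyphenyl)-3-oxopent-4-ynoate, via acid chloride 3 (not isolated)
Conditions: 1, 1-chloro-N,N,2-trimethylprop-1-en-1-amine (1.1 equiv), CH2Cl2, 0 °C → rt; then 2 (1.2 equiv), 2,6-lutidine (1.5 equiv), CH2Cl2, −20 °C → rt; filter, concentrate, use crude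
Reagents that add atoms: 1-chloro-N,N,2-trimethylprop-1-en-1-amine CC(C)=C(Cl)N(C)C (Cl of 3; none of its atoms remains in 4)
Why: C-acylation of a ketene acetal with an acid chloride: the electron-rich C2 of the push–pull alkene 2 should attack acid chloride 3 (made with the chloroenamine under neutral conditions, so that no HCl adds to the alkyne), and 2,6-lutidine should take the proton from the dimethoxycarbenium intermediate before chloride can dealkylate it, which restores the ketene acetal between ester and ynone carbonyl; no stereocentre arises.

Step 2
Reactants: 4 methyl 2-(dimethoxymethylidene)-5-(3,4-dimethoxyphenyl)-3-oxopent-4-ynoate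
Product: 5 methyl 2-(dimethoxymethylidene)-5-methoxy-5-(3,4-dimethoxyphenyl)-3-oxopent-4-enoate (E/Z mixture)
Conditions: MeOH (1.5 equiv), PBu3 (5 mol %), CH2Cl2, 0 °C → rt
Reagents that add atoms: methanol CO
Why: Phosphine-catalysed oxa-Michael addition of an alcohol to an ynone: PBu3 adds to the aryl-bearing alkyne carbon, the zwitterion deprotonates methanol and methoxide displaces the phosphine by addition–elimination, which converts the most electrophilic site of 4 into a vinylogous ester and installs the leaving group for the later closure of ring C; no stereocentre arises and the geometry of the new double bond is of no consequence.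

Step 3
Reactants: 5 methyl 2-(dimethoxymethylidene)-5-methoxy-5-(3,4-dimethoxyphenyl)-3-oxopent-4-enoate; 6 1,3-dimethoxypropan-2-one
Product: 9 2-(3,4-dimethoxyphenyl)-7-hydroxy-5,6,8-trimethoxy-4H-chromen-4-one, via open-chain adduct 7 (not isolated), via aryl enone 8 (not isolated)
Conditions: 6 (1.3 equiv), NaH (4 equiv), THF, 0 °C; then 5, 0 °C → rt; then MeOH, 0 → 65 °C; 2 M HCl
Reagents that add atoms: none
Why: Proposed new method: base-mediated [3+3] benzannulation (flavone numbering): the sodium enolate of the symmetric ketone 6 should replace one methoxy group at the ketene-acetal carbon of 5 by addition–elimination (C5–C6 bond, 7), the second α-carbon of the ketone should then acylate itself with the ester (C8–C8a bond), and the cyclohexenedione so formed should tautomerise to the resorcinol 8, whose C8a phenoxide adds to the β-methoxy enone and expels methoxide to give 9. The closest known reaction types are the [3+3] cyclocondensation of 1,3-dinucleophilic ketones with alkoxymethylene malonates or bis-acceptor ketene dithioacetals to phenols, and the methoxide-mediated Dieckmann closure of a methyl ketone onto a malonate ester used to make resorcinols. Ring A closes in a 6-(enolendo)-exo-trig Claisen mode and ring C in a 6-endo-trig oxa-Michael addition–elimination; no stereocentre is formed. Site selectivity in the first attack should follow carbanion stabilisation: addition at the ketene-acetal carbon gives a carbanion flanked by ester and ketone, addition at the enol-ether carbon of the side chain one flanked by the ketone alone. The ring closure needs carbon rather than oxygen as nucleophile and the ester rather than the ketone as electrophile: lactonisation to a 2-pyranone is reversible in methoxide/methanol whereas aromatisation is not, and the C4 carbonyl, a doubly vinylogous ester, is the poorer electrophile; as methoxide is the only alkoxide present, every exchange at ketene acetal, ester or enol ether is degenerate. The pattern of ring A follows from the building blocks: the ketone oxygen of 6 becomes the free 7-OH between 6- and 8-OMe, the surviving ketene-acetal methoxy is 5-OMe, and the ester carbonyl oxygen becomes O1.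

Compound list
1 | 3-(3,4-dimethoxyphenyl)prop-2-ynoic acid | COc1ccc(C#CC(=O)O)cc1OC | starting material
2 | methyl 3,3-dimethoxyprop-2-enoate | COC(=O)C=C(OC)OC | starting material
3 | 3-(3,4-dimethoxyphenyl)prop-2-ynoyl chloride | COc1ccc(C#CC(=O)Cl)cc1OC | intermediate
4 | methyl 2-(dimethoxymethylidene)-5-(3,4-dimethoxyphenyl)-3-oxopent-4-ynoate | COC(=O)C(=C(OC)OC)C(=O)C#Cc1ccc(OC)c(OC)c1 | intermediate
5 | methyl 2-(dimethoxymethylidene)-5-methoxy-5-(3,4-dimethoxyphenyl)-3-oxopent-4-enoate (E/Z mixture at C4=C5) | COC(=O)C(=C(OC)OC)C(=O)C=C(OC)c1ccc(OC)c(OC)c1 | intermediate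
6 | 1,3-dimethoxypropan-2-one | COCC(=O)COC | starting material
7 | methyl 3,4,6-trimethoxy-2-[3-methoxy-3-(3,4-dimethoxyphenyl)prop-2-enoyl]-5-oxohex-2-enoate (racemic at C4, double-bond geometries labile) | COCC(=O)C(OC)C(OC)=C(C(=O)OC)C(=O)C=C(OC)c1ccc(OC)c(OC)c1 | intermediate
8 | 1-(2,4-dihydroxy-3,5,6-trimethoxyphenyl)-3-methoxy-3-(3,4-dimethoxyphenyl)prop-2-en-1-one (E/Z mixture) | COC(=CC(=O)c1c(O)c(OC)c(O)c(OC)c1OC)c1ccc(OC)c(OC)c1 | intermediate
9 | 2-(3,4-dimethoxyphenyl)-7-hydroxy-5,6,8-trimethoxy-4H-chromen-4-one (7-hydroxy-3',4',5,6,8-pentamethoxyflavone) | COc1ccc(-c2cc(=O)c3c(OC)c(OC)c(O)c(OC)c3o2)cc1OC | target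

Total step count: 3. Longest linear sequence: 3 steps (1 → 4 → 5 → 9).

Steps most likely to fail

1. Step 3 (key step). The enolate oxygen, not the second α-carbon, may close on the ester, so that the sequence stalls at a 2-pyranone; or the second enolate may add to the ketone instead of the ester. Fallback, in known reaction types and through an isolated heterocycle: from 5 and 6, the condensation would be run with NaH in THF at 0 °C only, the conditions under which ketones and bis-acceptor ketene acetals are known to give 2-pyranones, and stopped at 4,5-dimethoxy-3-[3-methoxy-3-(3,4-dimethoxyphenyl)prop-2-enoyl]-6-(methoxymethyl)-2H-pyran-2-one F1. F1 would then undergo the known pyranone-to-benzene ring transformation with Mg(OMe)2 in MeOH at reflux (methanolysis of the lactone, magnesium-templated Claisen closure), and acidification would return to the route at 9.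

2. Step 1. Chloride may dealkylate the dimethoxycarbenium intermediate, or 2 may add to the ynone in conjugate fashion, so that the acyl ketene acetal is lost. Fallback: from 3, magnesium-mediated decarboxylative Claisen condensation with potassium methyl malonate (MgCl2, Et3N, MeCN) would give methyl 5-(3,4-dimethoxyphenyl)-3-oxopent-4-ynoate F2. Condensation of F2 with tetramethyl orthocarbonate in Ac2O (alkoxymethylenation of the active methylene group at the orthocarbonate level) would build the ketene acetal after the C–C bond and return to the route at 4.

3. Step 2. Methanol may also add across the push–pull double bond, or the acyl ketene acetal may be cleaved, during the conjugate addition. Fallback: from 2, acylation as in step 1 with (2E)-3-(3,4-dimethoxyphenyl)prop-2-enoyl chloride F3 (from the commercial acid) would give methyl (4E)-2-(dimethoxymethylidene)-5-(3,4-dimethoxyphenyl)-3-oxopent-4-enoate F4, which needs no methanol addition. Annulation of F4 with 6 under the conditions of step 3 would stop at the chalcone (2E)-1-(2,4-dihydroxy-3,5,6-trimethoxyphenyl)-3-(3,4-dimethoxyphenyl)prop-2-en-1-one F5, and oxidative cyclisation of F5 with I2 (cat.) in DMSO at 120 °C would return to the route at 9.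

Further compounds
F1 | step 3 | 4,5-dimethoxy-3-[3-methoxy-3-(3,4-dimethoxyphenyl)prop-2-enoyl]-6-(methoxymethyl)-2H-pyran-2-one | COCc1oc(=O)c(C(=O)C=C(OC)c2ccc(OC)c(OC)c2)c(OC)c1OC
F2 | step 1 | methyl 5-(3,4-dimethoxyphenyl)-3-oxopent-4-ynoate | COC(=O)CC(=O)C#Cc1ccc(OC)c(OC)c1
F3 | step 2 | (2E)-3-(3,4-dimethoxyphenyl)prop-2-enoyl chloride | COc1ccc(/C=C/C(Cl)=O)cc1OC
F4 | step 2 | methyl (4E)-2-(dimethoxymethylidene)-5-(3,4-dimethoxyphenyl)-3-oxopent-4-enoate | COC(=O)C(=C(OC)OC)C(=O)/C=C/c1ccc(OC)c(OC)c1
F5 | step 2 | (2E)-1-(2,4-dihydroxy-3,5,6-trimethoxyphenyl)-3-(3,4-dimethoxyphenyl)prop-2-en-1-one | COc1ccc(/C=C/C(=O)c2c(O)c(OC)c(O)c(OC)c2OC)cc1OC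
A1 | direct plan | 2,3,5,6-tetramethoxyphenol | COc1cc(OC)c(OC)c(O)c1OC
A2 | direct plan | 3-(3,4-dimethoxyphenyl)prop-2-ynoyl chloride | COc1ccc(C#CC(=O)Cl)cc1OC
A3 | direct plan | 3-(3,4-dimethoxyphenyl)-1-(4-hydroxy-2,3,5,6-tetramethoxyphenyl)prop-2-yn-1-one | COc1ccc(C#CC(=O)c2c(OC)c(OC)c(O)c(OC)c2OC)cc1OC
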